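**Retrosynthetic overview**
1. The route rests on one feature: a trans-fused decalin (ring A = C1–C5 and C10; ring B = C5–C10) whose quaternary C5 (angular CH3) lies next to the C4 methine (C4–CH3), with a C8=C9 alkene in ring B as the handle for the C7 (isopropenyl) / C8 (OH) / C9 (O-acyl) triad.
2. Late stage, backwards: the C2 carbinol comes from the ketone, which stays a dioxolane until the C9 ester is in place. The ester comes from stannylene-directed acylation of the 8α,9α-diol. C7–isopropenyl and C8–OH come from trans-diaxial opening of a 7α,8α-epoxide of the 9α-hydroxy-Δ7 alkene, which is reached from C8=C9 by α-face dihydroxylation and syn-elimination of the C8 hydroxyl.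
3. Key disconnection: C5–C10 and C6–C7 are made in one intramolecular Diels–Alder reaction of a 2-methylidene aldehyde (C5=C6, formyl = latent angular methyl) with the tethered (E)-diene C7=C8–C9=C10. Rings A and B form together, and CHO is then reduced to CH3.
4. The trienal comes from the chiral pool: the (R)-hemiester of 3-methylglutaric acid supplies C4. Its methyl ester arm is built into the C2 ketal and the diene (Claisen condensation, allylphosphonate olefination); its acid arm becomes the 2-methylidene aldehyde.

Key step: step 9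

Remark: positions are numbered as in the overview, α is the face of H10 and β the face of the C5 methyl group; compound 1 is assumed to be purchased as the enantiopure (R)-hemiester, whose acid arm becomes C5/CHO and whose ester arm becomes C3/C2.

**Route**

Step 1
Reactants: 1 (3R)-5-methoxy-3-methyl-5-oxopentanoic acid
Product: 2 1-tert-butyl 5-methyl (3S)-3-methylpentanedioate
Conditions: t-BuOC(=NH)CCl3 (2 equiv), BF3·OEt2 (cat.), cyclohexane/CH2Cl2, rt
Reagents that add atoms: tert-butyl 2,2,2-trichloroacetimidate, CC(C)(C)OC(=N)C(Cl)(Cl)Cl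
Why: Acid-catalysed O-alkylation of the carboxylic acid by the trichloroacetimidate (tert-butyl ester formation) differentiates the two termini as a hindered, hydride- and enolate-resistant tert-butyl ester and a reactive methyl ester without touching the C3 stereocentre.

Step 2
Reactants: 2 1-tert-butyl 5-methyl (3S)-3-methylpentanedioate; 3 N-methoxy-N-methylacetamide
Product: 4 tert-butyl (3S)-7-[methoxy(methyl)amino]-3-methyl-5,7-dioxoheptanoate
Conditions: 3 and LiN(i-Pr)2 (2.6 equiv each), THF, −78 °C; then 2, −78 → −20 °C; AcOH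
Reagents that add atoms: none
Why: Crossed Claisen condensation in which the amide enolate attacks the unhindered methyl ester in preference to the tert-butyl ester, the β-keto amide being held as its enolate until the quench so that no second addition occurs.

Step 3
Reactants: 4 tert-butyl (3S)-7-[methoxy(methyl)amino]-3-methyl-5,7-dioxoheptanoate
Product: 5 tert-butyl (3S)-4-(2-{2-[methoxy(methyl)amino]-2-oxoethyl}-1,3-dioxolan-2-yl)-3-methylbutanoate
Conditions: TMSOCH2CH2OTMS (2 equiv), TMSOTf (5 mol%), CH2Cl2, −78 → −20 °C; pyridine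
Reagents that add atoms: 1,2-bis(trimethylsilyloxy)ethane, C[Si](C)(C)OCCO[Si](C)(C)C
Why: Silyl-triflate-catalysed dioxolane formation from the bis-silyl glycol, driven by formation of hexamethyldisiloxane, protects the future C2 ketone under conditions that spare the tert-butyl ester and the N-methoxy amide.

Step 4
Reactants: 5 tert-butyl (3S)-4-(2-{2-[methoxy(methyl)amino]-2-oxoethyl}-1,3-dioxolan-2-yl)-3-methylbutanoate
Product: 6 tert-butyl (3S)-3-methyl-4-[2-(2-oxoethyl)-1,3-dioxolan-2-yl]butanoate
Conditions: i-Bu2AlH (1.2 equiv), THF, −78 °C; aq. potassium sodium tartrate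
Reagents that add atoms: none
Why: Hydride reduction of the N-methoxy-N-methylamide stops at the chelated aluminium hemiaminal, which gives the aldehyde (future C10) on work-up, while the tert-butyl ester does not react at −78 °C.

Step 5
Reactants: 6 tert-butyl (3S)-3-methyl-4-[2-(2-oxoethyl)-1,3-dioxolan-2-yl]butanoate; 7 diethyl allylphosphonate
Product: 8 tert-butyl (3S)-3-methyl-4-{2-[(2E)-penta-2,4-dien-1-yl]-1,3-dioxolan-2-yl}butanoate
Conditions: 7, n-BuLi, THF, −78 °C; HMPA; then 6, −78 °C → rt; aq. NH4Cl
Reagents that add atoms: none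
Why: Horner–Wadsworth–Emmons-type olefination through α-attack of the lithiated allylphosphonate and syn-elimination of phosphate from the equilibrated adduct should give the (E)-configured terminal diene C10=C9–C8=C7.

Step 6
Reactants: 8 tert-butyl (3S)-3-methyl-4-{2-[(2E)-penta-2,4-dien-1-yl]-1,3-dioxolan-2-yl}butanoate
Product: 9 (3R)-3-methyl-4-{2-[(2E)-penta-2,4-dien-1-yl]-1,3-dioxolan-2-yl}butan-1-ol
Conditions: LiAlH4, Et2O, 0 °C; H2O, aq. NaOH
Reagents that add atoms: none
Why: Ester reduction with LiAlH4 gives the primary alcohol, the unactivated diene and the dioxolane being inert to the hydride.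

Step 7
Reactants: 9 (3R)-3-methyl-4-{2-[(2E)-penta-2,4-dien-1-yl]-1,3-dioxolan-2-yl}butan-1-ol
Product: 10 (3R)-3-methyl-4-{2-[(2E)-penta-2,4-dien-1-yl]-1,3-dioxolan-2-yl}butanal
Conditions: TEMPO (10 mol%), PhI(OAc)2 (1.2 equiv), CH2Cl2, rt
Reagents that add atoms: none
Why: Oxoammonium (TEMPO) oxidation of the primary alcohol stops at the aldehyde and leaves the diene, the ketal and the non-epimerisable β-stereocentre untouched.

Step 8
Reactants: 10 (3R)-3-methyl-4-{2-[(2E)-penta-2,4-dien-1-yl]-1,3-dioxolan-2-yl}butanal
Product: 11 (3S)-3-methyl-2-methylidene-4-{2-[(2E)-penta-2,4-dien-1-yl]-1,3-dioxolan-2-yl}butanal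
Conditions: 37% aq. CH2O, pyrrolidine (10 mol%), EtCO2H (10 mol%), i-PrOH, 25–40 °C; worked up cold and used at once
Reagents that add atoms: formaldehyde, C=O
Why: Amine-catalysed Mannich condensation with formaldehyde followed by β-elimination of the amine (aldehyde α-methylenation) installs the C5=C6 dienophile, the neighbouring stereocentre not being conjugated with the enamine or iminium intermediates and therefore kept.

Step 9
Reactants: 11 (3S)-3-methyl-2-methylidene-4-{2-[(2E)-penta-2,4-dien-1-yl]-1,3-dioxolan-2-yl}butanal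
Product: 12 trans-fused 5β-formyl-4β-methyl-Δ8-octalin-2-one ethylene ketal (10α-H)
Conditions: Me2AlCl (1.5 equiv), CH2Cl2 (0.02 M), −78 → −30 °C; aq. NaHCO3
Reagents that add atoms: none
Why: A concerted, asynchronous [4+2] cycloaddition in which the Me2AlCl-complexed 2-alkylacrolein (C5=C6) adds suprafacially to the tethered (E)-diene (C7=C8–C9=C10), the closest known reaction type being the Lewis-acid-promoted intramolecular Diels–Alder reaction of 1,7,9-decatrienes whose activating group sits on the tethered dienophile carbon. Ring A closes in the fused mode as a six-membered chair made of C5, C10 and the tether C1–C4 when the C5–C10 bond forms, and ring B is the cyclohexene generated by the cycloaddition itself, completed by the C6–C7 bond. C5 becomes quaternary with the formyl group endo under C8–C9, which sets formyl and H10 trans across the new ring fusion, and C10 follows from the E geometry of the C9=C10 bond. The diene face that is attacked is dictated by C4: in the chair-like tether its methyl group is equatorial and anti to the forming C5–C10 bond, whereas the other chair would put it axial, eclipsed with the methylidene carbon and syn-axial to a dioxolane oxygen. The step needs endo (trans-fused) over exo (cis-fused) selectivity and one diene face; the first is secured by secondary overlap of the complexed formyl group, the second by the C4 methyl group, while the regiochemistry is fixed by the tether, matches the polarisation of both partners (electrophilic C6 to the unsubstituted diene terminus C7) and is helped by the gem-dialkoxy C2, which favours the folded conformer.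

Step 10
Reactants: 12 trans-fused 5β-formyl-4β-methyl-Δ8-octalin-2-one ethylene ketal (10α-H)
Product: 14 trans-fused 4β,5β-dimethyl-Δ8-octalin-2-one ethylene ketal (10α-H), via hydrazone 13 (not isolated)
Conditions: N2H4·H2O, KOH, diethylene glycol, 130 °C then 200 °C (−H2O)
Reagents that add atoms: none
Why: Wolff–Kishner reduction (Huang-Minlon procedure), in which hydrazine condenses even with the neopentyl aldehyde and base-induced loss of N2 from the hydrazone gives the angular methyl group, the ketal and the isolated alkene being stable to hot KOH and no stereocentre being epimerisable.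

Step 11
Reactants: 14 trans-fused 4β,5β-dimethyl-Δ8-octalin-2-one ethylene ketal (10α-H)
Product: 15 8α,9α-dihydroxy-4β,5β-dimethyl-trans-decalin-2-one ethylene ketal
Conditions: OsO4 (2 mol%), N-methylmorpholine N-oxide (1.5 equiv), acetone/H2O (5:1), rt; aq. Na2SO3
Reagents that add atoms: N-methylmorpholine N-oxide, C[N+]1([O-])CCOCC1; water, O
Why: Catalytic syn-dihydroxylation (osmate ester formation, then hydrolysis) should take place on the α face, because the axial C5 methyl group is syn-axial to the β face at C9 and C7, and this sets both C8–O and C9–O α.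

Step 12
Reactants: 15 8α,9α-dihydroxy-4β,5β-dimethyl-trans-decalin-2-one ethylene ketal
Product: 17 9α-benzoyloxy-8α-hydroxy-4β,5β-dimethyl-trans-decalin-2-one ethylene ketal, via stannylene acetal 16 (not isolated)
Conditions: Bu2SnO (1.05 equiv), toluene, reflux (−H2O); then BzCl (1.05 equiv), 0 °C → rt
Reagents that add atoms: benzoyl chloride, O=C(Cl)c1ccccc1
Why: Stannylene-acetal-mediated monoacylation, in which the equatorial oxygen of the dibutylstannylene acetal of a cyclohexane cis-diol is the nucleophilic one, so that benzoyl chloride should acylate O9 and leave the axial C8 hydroxyl free.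

Step 13
Reactants: 17 9α-benzoyloxy-8α-hydroxy-4β,5β-dimethyl-trans-decalin-2-one ethylene ketal
Product: 19 9α-benzoyloxy-4β,5β-dimethyl-Δ7-octalin-2-one ethylene ketal (trans-fused), via sulfamate ester 18 (not isolated)
Conditions: Burgess reagent (MeO2CN(−)SO2N(+)Et3, 2 equiv), benzene, rt then 70 °C
Reagents that add atoms: none
Why: Burgess dehydration, a thermal syn (Ei) elimination of the sulfamate ester, in which the only hydrogen cis to the axial 8α-oxygen is 7α-H (9-H is trans-diaxial to it), so that the alkene can form only between C7 and C8 and the C9 oxygen keeps its configuration.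

Step 14
Reactants: 19 9α-benzoyloxy-4β,5β-dimethyl-Δ7-octalin-2-one ethylene ketal (trans-fused)
Product: 20 9α-hydroxy-4β,5β-dimethyl-Δ7-octalin-2-one ethylene ketal (trans-fused)
Conditions: K2CO3 (0.3 equiv), MeOH, rt
Reagents that add atoms: none
Why: Base-catalysed transesterification (methanolysis) of the benzoate releases the allylic alcohol, nothing else in the molecule being base-sensitive.

Step 15
Reactants: 20 9α-hydroxy-4β,5β-dimethyl-Δ7-octalin-2-one ethylene ketal (trans-fused)
Product: 21 7α,8α-epoxy-9α-hydroxy-4β,5β-dimethyl-trans-decalin-2-one ethylene ketal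
Conditions: mCPBA (1.3 equiv), NaHCO3, CH2Cl2, 0 °C
Reagents that add atoms: 3-chloroperoxybenzoic acid, O=C(OO)c1cccc(Cl)c1
Why: Hydroxyl-directed peracid epoxidation (Henbest effect), in which hydrogen bonding of the peracid to the pseudo-equatorial 9α-hydroxyl delivers oxygen to the α face, also the face remote from the axial C5 methyl group, and so sets C7 and C8 of the epoxide.

Step 16
Reactants: 21 7α,8α-epoxy-9α-hydroxy-4β,5β-dimethyl-trans-decalin-2-one ethylene ketal; 22 isopropenylmagnesium bromide
Product: 23 8α,9α-dihydroxy-7β-isopropenyl-4β,5β-dimethyl-trans-decalin-2-one ethylene ketal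
Conditions: 22 (5 equiv), CuI (0.3 equiv), THF, −30 → 0 °C; aq. NH4Cl
Reagents that add atoms: none
Why: Copper-catalysed Grignard opening of the epoxide by SN2 attack with inversion at C7 follows the trans-diaxial (Fürst–Plattner) course and should give axial 7β-isopropenyl and axial 8α-hydroxyl, attack at C8 needing a twist-boat and being further retarded by the neighbouring C9 alkoxide.

Step 17
Reactants: 24 (2E)-3-methylpent-2-enoic acid
Product: 25 (2E)-3-methylpent-2-enoyl chloride
Conditions: Me2C=C(Cl)NMe2 (1.1 equiv), CH2Cl2, 0 °C → rt; used as the crude solution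
Reagents that add atoms: 1-chloro-N,N,2-trimethylprop-1-en-1-amine, CC(C)=C(Cl)N(C)C
Why: Neutral conversion of the acid into its chloride with the α-chloroenamine avoids HCl and amine bases, so that no vinylketene can form and the E geometry of the β,β-disubstituted enoate is kept.

Step 18
Reactants: 23 8α,9α-dihydroxy-7β-isopropenyl-4β,5β-dimethyl-trans-decalin-2-one ethylene ketal; 25 (2E)-3-methylpent-2-enoyl chloride
Product: 27 8α-hydroxy-7β-isopropenyl-4β,5β-dimethyl-9α-[(2E)-3-methylpent-2-enoyloxy]-trans-decalin-2-one ethylene ketal, via stannylene acetal 26 (not isolated)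
Conditions: Bu2SnO (1.05 equiv), toluene, reflux (−H2O); then 25 (1.2 equiv), 0 °C → rt
Reagents that add atoms: none
Why: Stannylene-acetal-mediated acylation again selects the equatorial O9 over the axial O8 and needs no base, so that the E geometry of the acyl group is preserved, while C2 is still masked as the ketal and cannot compete.

Step 19
Reactants: 27 8α-hydroxy-7β-isopropenyl-4β,5β-dimethyl-9α-[(2E)-3-methylpent-2-enoyloxy]-trans-decalin-2-one ethylene ketal
Product: 28 8α-hydroxy-7β-isopropenyl-4β,5β-dimethyl-9α-[(2E)-3-methylpent-2-enoyloxy]-trans-decalin-2-one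
Conditions: PPTS (0.3 equiv), acetone/H2O (10:1), 50 °C
Reagents that add atoms: water, O
Why: Acid-catalysed hydrolysis of the dioxolane (ketal exchange into aqueous acetone) under weakly acidic conditions should free the C2 ketone without ester migration or protonation of the isopropenyl group.

Step 20
Reactants: 28 8α-hydroxy-7β-isopropenyl-4β,5β-dimethyl-9α-[(2E)-3-methylpent-2-enoyloxy]-trans-decalin-2-one
Product: 29 CNP0129603.2, 2α,8α-dihydroxy-7β-isopropenyl-4β,5β-dimethyl-9α-[(2E)-3-methylpent-2-enoyloxy]-trans-decalin (10α-H)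
Conditions: LiBH(s-Bu)3 (2.2 equiv), THF, −78 °C; AcOH, −78 °C
Reagents that add atoms: none
Why: Ketone reduction with the bulky trialkylborohydride occurs by equatorial attack on the unhindered cyclohexanone and should give the axial 2α-alcohol, the β,β-disubstituted enoate ester not being reduced at −78 °C.

**Compound list**
1 | (3R)-5-methoxy-3-methyl-5-oxopentanoic acid [(R)-3-methylglutaric acid monomethyl ester] | COC(=O)C[C@H](C)CC(=O)O | starting material
2 | 1-tert-butyl 5-methyl (3S)-3-methylpentanedioate | COC(=O)C[C@H](C)CC(=O)OC(C)(C)C | intermediate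
3 | N-methoxy-N-methylacetamide | CC(=O)N(C)OC | starting material
4 | tert-butyl (3S)-7-[methoxy(methyl)amino]-3-methyl-5,7-dioxoheptanoate | CON(C)C(=O)CC(=O)C[C@H](C)CC(=O)OC(C)(C)C | intermediate
5 | tert-butyl (3S)-4-(2-{2-[methoxy(methyl)amino]-2-oxoethyl}-1,3-dioxolan-2-yl)-3-methylbutanoate | CON(C)C(=O)CC1(OCCO1)C[C@H](C)CC(=O)OC(C)(C)C | intermediate
6 | tert-butyl (3S)-3-methyl-4-[2-(2-oxoethyl)-1,3-dioxolan-2-yl]butanoate | O=CCC1(OCCO1)C[C@H](C)CC(=O)OC(C)(C)C | intermediate
7 | diethyl allylphosphonate | C=CCP(=O)(OCC)OCC | starting material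
8 | tert-butyl (3S)-3-methyl-4-{2-[(2E)-penta-2,4-dien-1-yl]-1,3-dioxolan-2-yl}butanoate | C=C/C=C/CC1(OCCO1)C[C@H](C)CC(=O)OC(C)(C)C | intermediate
9 | (3R)-3-methyl-4-{2-[(2E)-penta-2,4-dien-1-yl]-1,3-dioxolan-2-yl}butan-1-ol | C=C/C=C/CC1(OCCO1)C[C@H](C)CCO | intermediate
10 | (3R)-3-methyl-4-{2-[(2E)-penta-2,4-dien-1-yl]-1,3-dioxolan-2-yl}butanal | C=C/C=C/CC1(OCCO1)C[C@H](C)CC=O | intermediate
11 | (3S)-3-methyl-2-methylidene-4-{2-[(2E)-penta-2,4-dien-1-yl]-1,3-dioxolan-2-yl}butanal | C=C(C=O)[C@@H](C)CC1(OCCO1)C/C=C/C=C | intermediate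
12 | trans-fused 5β-formyl-4β-methyl-Δ8-octalin-2-one ethylene ketal (10α-H) | C1C[C@]2(C=O)[C@@H](C)CC3(OCCO3)C[C@H]2C=C1 | intermediate
13 | hydrazone of 12 at the C5 formyl group | C1C[C@]2(/C=N/N)[C@@H](C)CC3(OCCO3)C[C@H]2C=C1 | intermediate (not isolated)
14 | trans-fused 4β,5β-dimethyl-Δ8-octalin-2-one ethylene ketal (10α-H) | C1C[C@]2(C)[C@@H](C)CC3(OCCO3)C[C@H]2C=C1 | intermediate
15 | 8α,9α-dihydroxy-4β,5β-dimethyl-trans-decalin-2-one ethylene ketal | C1C[C@]2(C)[C@@H](C)CC3(OCCO3)C[C@H]2[C@H](O)[C@@H]1O | intermediate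
16 | 8α,9α-O-dibutylstannylene acetal of 15 | C1C[C@]2(C)[C@@H](C)CC3(OCCO3)C[C@H]2[C@@H]4O[Sn](CCCC)(CCCC)O[C@H]14 | intermediate (not isolated)
17 | 9α-benzoyloxy-8α-hydroxy-4β,5β-dimethyl-trans-decalin-2-one ethylene ketal | C1C[C@]2(C)[C@@H](C)CC3(OCCO3)C[C@H]2[C@H](OC(=O)c4ccccc4)[C@@H]1O | intermediate
18 | 8α-O-[N-(methoxycarbonyl)sulfamate] of 17, triethylammonium salt | C1C[C@]2(C)[C@@H](C)CC3(OCCO3)C[C@H]2[C@H](OC(=O)c4ccccc4)[C@@H]1OS(=O)(=O)[N-]C(=O)OC.CC[NH+](CC)CC | intermediate (not isolated)
19 | 9α-benzoyloxy-4β,5β-dimethyl-Δ7-octalin-2-one ethylene ketal (trans-fused) | C[C@H]1CC2(OCCO2)C[C@H]3[C@H](OC(=O)c4ccccc4)C=CC[C@]13C | intermediate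
20 | 9α-hydroxy-4β,5β-dimethyl-Δ7-octalin-2-one ethylene ketal (trans-fused) | C[C@H]1CC2(OCCO2)C[C@H]3[C@H](O)C=CC[C@]13C | intermediate
21 | 7α,8α-epoxy-9α-hydroxy-4β,5β-dimethyl-trans-decalin-2-one ethylene ketal | C[C@H]1CC2(OCCO2)C[C@H]3[C@H](O)[C@@H]4O[C@@H]4C[C@]13C | intermediate
22 | isopropenylmagnesium bromide | CC(=C)[Mg]Br | starting material
23 | 8α,9α-dihydroxy-7β-isopropenyl-4β,5β-dimethyl-trans-decalin-2-one ethylene ketal | C=C(C)[C@H]1C[C@]2(C)[C@@H](C)CC3(OCCO3)C[C@H]2[C@H](O)[C@@H]1O | intermediate
24 | (2E)-3-methylpent-2-enoic acid | CC/C(C)=C/C(=O)O | starting material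
25 | (2E)-3-methylpent-2-enoyl chloride | CC/C(C)=C/C(=O)Cl | intermediate
26 | 8α,9α-O-dibutylstannylene acetal of 23 | C=C(C)[C@H]1C[C@]2(C)[C@@H](C)CC3(OCCO3)C[C@H]2[C@@H]4O[Sn](CCCC)(CCCC)O[C@H]14 | intermediate (not isolated)
27 | 8α-hydroxy-7β-isopropenyl-4β,5β-dimethyl-9α-[(2E)-3-methylpent-2-enoyloxy]-trans-decalin-2-one ethylene ketal | C=C(C)[C@H]1C[C@]2(C)[C@@H](C)CC3(OCCO3)C[C@H]2[C@H](OC(=O)/C=C(\C)CC)[C@@H]1O | intermediate
28 | 8α-hydroxy-7β-isopropenyl-4β,5β-dimethyl-9α-[(2E)-3-methylpent-2-enoyloxy]-trans-decalin-2-one | C=C(C)[C@H]1C[C@]2(C)[C@@H](C)CC(=O)C[C@H]2[C@H](OC(=O)/C=C(\C)CC)[C@@H]1O | intermediate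
29 | CNP0129603.2, 2α,8α-dihydroxy-7β-isopropenyl-4β,5β-dimethyl-9α-[(2E)-3-methylpent-2-enoyloxy]-trans-decalin (10α-H) | C=C(C)[C@H]1C[C@]2(C)[C@@H](C)C[C@H](O)C[C@H]2[C@H](OC(=O)/C=C(\C)CC)[C@@H]1O | target

**Step count and risk**

Total step count: 20. Longest linear sequence: 19 steps (steps 1–16 and 18–20); step 17 is a one-step side branch.

Steps most likely to fail:

1. Step 9 (key step). The preference for the formyl-endo transition state may be too small, so that material leaks into the cis-fused series, or the Lewis acid may ionise the dioxolane. The fallback keeps the cycloaddition but adds a steric directing group on the diene, so that no strong Lewis acid is needed. It sets out from 6: dibromo-olefination (CBr4, PPh3) should give tert-butyl (3S)-4-[2-(3,3-dibromoprop-2-en-1-yl)-1,3-dioxolan-2-yl]-3-methylbutanoate F1. Mono-coupling of the bromine trans to the chain with tributyl(vinyl)stannane (Pd2(dba)3, tri(2-furyl)phosphine) should give the (Z)-bromodiene ester F2. Reduction, oxidation and methylenation as in steps 6–8 should then give the bromodiene alcohol F3, the bromodiene aldehyde F4 and the bromotrienal F5. In the thermal cyclisation of F5 (toluene, 80–110 °C, BHT) the C9 bromine clashes with C2 of the tether only in the cis-fused transition state, so the trans-fused 9-bromo adduct F6 should prevail. Hydrodebromination (Pd(PPh3)4, Bu3SnH) brings the sequence back to the route at 12.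

2. Step 13. The hindered axial sulfamate may form slowly, or may collapse by ionisation or substitution and not by syn-elimination. The fallback replaces the diol/elimination sequence by an epoxide rearrangement and sets out from 14: mCPBA should epoxidise the α face to the 8α,9α-epoxide F7, and base-induced rearrangement with LiNEt2 (proton removal from C7, cleavage of the C8–O bond) would give the allylic alcohol directly, coming back to the route at 20. Its weak point is competing removal of the tertiary C10 hydrogen, which is why it is the second choice.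

3. Step 16. The nucleophile must enter C7 syn-axial to the C5 methyl group, so the opening may be slow, or may be diverted to bromohydrin formation or to attack at C8. The fallback uses a slimmer carbon nucleophile and sets out from 21: trans-diaxial opening with LiC≡CH·H2NCH2CH2NH2 in DMSO should give the 7β-ethynyl-8α,9α-diol F8. Zirconium-catalysed methylalumination of the alkyne (Me3Al, Cp2ZrCl2; then H2O) then converts the ethynyl into the isopropenyl group and comes back to the route at 23.

**Further compounds**
F1 | step 9 | tert-butyl (3S)-4-[2-(3,3-dibromoprop-2-en-1-yl)-1,3-dioxolan-2-yl]-3-methylbutanoate | BrC(Br)=CCC1(OCCO1)C[C@H](C)CC(=O)OC(C)(C)C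
F2 | step 9 | tert-butyl (3S)-4-{2-[(2Z)-3-bromopenta-2,4-dien-1-yl]-1,3-dioxolan-2-yl}-3-methylbutanoate | C=C/C(Br)=C/CC1(OCCO1)C[C@H](C)CC(=O)OC(C)(C)C
F3 | step 9 | (3R)-4-{2-[(2Z)-3-bromopenta-2,4-dien-1-yl]-1,3-dioxolan-2-yl}-3-methylbutan-1-ol | C=C/C(Br)=C/CC1(OCCO1)C[C@H](C)CCO
F4 | step 9 | (3R)-4-{2-[(2Z)-3-bromopenta-2,4-dien-1-yl]-1,3-dioxolan-2-yl}-3-methylbutanal | C=C/C(Br)=C/CC1(OCCO1)C[C@H](C)CC=O
F5 | step 9 | (3S)-4-{2-[(2Z)-3-bromopenta-2,4-dien-1-yl]-1,3-dioxolan-2-yl}-3-methyl-2-methylidenebutanal | C=C/C(Br)=C/CC1(OCCO1)C[C@H](C)C(=C)C=O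
F6 | step 9 | trans-fused 9-bromo-5β-formyl-4β-methyl-Δ8-octalin-2-one ethylene ketal (10α-H) | C1C[C@]2(C=O)[C@@H](C)CC3(OCCO3)C[C@H]2C(Br)=C1
F7 | step 13 | 8α,9α-epoxy-4β,5β-dimethyl-trans-decalin-2-one ethylene ketal | C1C[C@]2(C)[C@@H](C)CC3(OCCO3)C[C@H]2[C@@H]4O[C@H]14
F8 | step 16 | 7β-ethynyl-8α,9α-dihydroxy-4β,5β-dimethyl-trans-decalin-2-one ethylene ketal | C#C[C@H]1C[C@]2(C)[C@@H](C)CC3(OCCO3)C[C@H]2[C@H](O)[C@@H]1O
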